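**Retrosynthetic overview**
1. Cryptomerin A ⇒ its mono-benzyl ether (benzyl on O-7 of the acacetin unit) by a final debenzylation.
2. Key disconnection: the diaryl ether bond C-6(acacetin unit)–O-4'(apigenin unit) ⇒ unprotected apigenin as O-nucleophile + 6-iodo-7-O-benzylacacetin as electrophile, joined by a new site-selective Cu-catalysed O-arylation.
3. 6-Iodide ⇒ 5-OH-directed C-6 iodination of 7-O-benzylacacetin ⇒ acacetin.
4. Ring order: no ring is built; both 2-aryl-chromen-4-one systems are bought intact (acacetin, apigenin) and only joined.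

Assumption: the target SMILES has no stereocentre or other stereogenic element, so the compound is achiral and no stereocontrol is needed; acacetin and apigenin are taken as inexpensive catalogue flavones.

**Step 1**
Reactants: 1 acacetin (5,7-dihydroxy-2-(4-methoxyphenyl)-4H-chromen-4-one)
Product: 3 7-O-benzylacacetin (7-(benzyloxy)-5-hydroxy-2-(4-methoxyphenyl)-4H-chromen-4-one)
Conditions: BnBr (1.1 equiv), K2CO3 (1.5 equiv), DMF, rt
Reagents that add atoms: benzyl bromide (2), BrCc1ccccc1
Why: Williamson ether synthesis; carbonate ionises only the 7-OH (vinylogous acid, pKa about 7) while the 5-OH stays locked in its hydrogen bond to C-4=O, so O-7 is benzylated selectively and no stereocentre is formed.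

**Step 2**
Reactants: 3 7-O-benzylacacetin
Product: 5 6-iodo-7-O-benzylacacetin (7-(benzyloxy)-5-hydroxy-6-iodo-2-(4-methoxyphenyl)-4H-chromen-4-one)
Conditions: BnMe3N+ ICl2– (1.1 equiv), CaCO3 (1.5 equiv), CH2Cl2–MeOH (5:2), rt
Reagents that add atoms: benzyltrimethylammonium dichloroiodate (4), C[N+](C)(C)Cc1ccccc1.Cl[I-]Cl
Why: Electrophilic aromatic iodination (SEAr); 5-hydroxy-7-alkoxyflavones with a free, chelated 5-OH are iodinated at C-6 (ortho to that phenol) by this buffered reagent, while the chromone-deactivated anisyl ring and C-3 are left alone; no stereocentre is formed.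

**Step 3**
Reactants: 5 6-iodo-7-O-benzylacacetin; 6 apigenin (5,7-dihydroxy-2-(4-hydroxyphenyl)-4H-chromen-4-one)
Product: 8 mono-O-benzylcryptomerin A [7-(benzyloxy)-6-[4-(5,7-dihydroxy-4-oxo-4H-chromen-2-yl)phenoxy]-5-hydroxy-2-(4-methoxyphenyl)-4H-chromen-4-one], via apigenin dipotassium bisphenoxide 7 (not isolated)
Conditions: 6 (2 equiv), K3PO4 (5 equiv), DMSO, rt; then 5, CuI (20 mol %), picolinic acid (40 mol %), 90 °C, Ar
Reagents that add atoms: none
Why: Proposed new method: a site-selective Ullmann-type O-arylation of a fully unprotected trihydroxyflavone by a 5-hydroxy-6-iodoflavone. In dianion 7 the 4'-phenoxide (conjugate acid pKa about 9) is the more basic and more nucleophilic oxygen, the 7-phenoxide (pKa about 7) is a vinylogous carboxylate that acts as a spectator, and the 5-OH stays hydrogen-bonded to C-4=O. The anionic picolinate–Cu(I) centre should therefore bind the 4'-oxygen preferentially, and this electron-richer Cu(I) phenoxide should also activate the C–I bond of 5 fastest (Curtin–Hammett selection, both effects in the same direction), before C–O reductive elimination closes the hindered C-6–O-4' ether. The closest known reaction types are the CuI/picolinic acid Ullmann synthesis of sterically hindered diaryl ethers and the dianion-controlled O-alkylation of dihydroxy(iso)flavones at the more basic phenoxide, neither shown for joining two flavones or for a di-ortho-oxygenated 6-iodoflavone electrophile. No stereocentre is formed.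

**Step 4**
Reactants: 8 mono-O-benzylcryptomerin A
Product: 9 cryptomerin A (6-[4-(5,7-dihydroxy-4-oxo-4H-chromen-2-yl)phenoxy]-5,7-dihydroxy-2-(4-methoxyphenyl)-4H-chromen-4-one)
Conditions: H2 (1 atm), 10% Pd/C, THF–MeOH (1:1), rt
Reagents that add atoms: none
Why: Catalytic hydrogenolysis of the benzyl aryl ether; the diaryl ether, the aryl methyl ether and the vinylogous-ester C2=C3 bonds of both chromones are inert at 1 atm and room temperature, and the achiral target has no stereocentre to set.

**Compound list**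
1 | acacetin; 5,7-dihydroxy-2-(4-methoxyphenyl)-4H-chromen-4-one | COc1ccc(-c2cc(=O)c3c(O)cc(O)cc3o2)cc1 | starting material
2 | benzyl bromide | BrCc1ccccc1 | starting material
3 | 7-O-benzylacacetin; 7-(benzyloxy)-5-hydroxy-2-(4-methoxyphenyl)-4H-chromen-4-one | COc1ccc(-c2cc(=O)c3c(O)cc(OCc4ccccc4)cc3o2)cc1 | intermediate
4 | benzyltrimethylammonium dichloroiodate | C[N+](C)(C)Cc1ccccc1.Cl[I-]Cl | starting material
5 | 6-iodo-7-O-benzylacacetin; 7-(benzyloxy)-5-hydroxy-6-iodo-2-(4-methoxyphenyl)-4H-chromen-4-one | COc1ccc(-c2cc(=O)c3c(O)c(I)c(OCc4ccccc4)cc3o2)cc1 | intermediate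
6 | apigenin; 5,7-dihydroxy-2-(4-hydroxyphenyl)-4H-chromen-4-one | O=c1cc(-c2ccc(O)cc2)oc2cc(O)cc(O)c12 | starting material
7 | apigenin dipotassium bisphenoxide; dipotassium 4-(5-hydroxy-7-oxido-4-oxo-4H-chromen-2-yl)phenolate | [K+].[K+].O=c1cc(-c2ccc([O-])cc2)oc2cc([O-])cc(O)c12 | intermediate (not isolated)
8 | mono-O-benzylcryptomerin A; 7-(benzyloxy)-6-[4-(5,7-dihydroxy-4-oxo-4H-chromen-2-yl)phenoxy]-5-hydroxy-2-(4-methoxyphenyl)-4H-chromen-4-one | COc1ccc(-c2cc(=O)c3c(O)c(Oc4ccc(-c5cc(=O)c6c(O)cc(O)cc6o5)cc4)c(OCc7ccccc7)cc3o2)cc1 | intermediate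
9 | cryptomerin A; 6-[4-(5,7-dihydroxy-4-oxo-4H-chromen-2-yl)phenoxy]-5,7-dihydroxy-2-(4-methoxyphenyl)-4H-chromen-4-one | COc1ccc(-c2cc(=O)c3c(O)c(Oc4ccc(-c5cc(=O)c6c(O)cc(O)cc6o5)cc4)c(O)cc3o2)cc1 | target

**Totals**
Total step count: 4. Longest linear sequence: 4 (1 → 3 → 5 → 8 → 9; apigenin 6 enters in step 3).

**Three steps most likely to fail**

Step 3 (the proposed new site-selective O-arylation). The risks are arylation at O-7 of apigenin, double arylation, and hydrodeiodination of the hindered iodide. The fallback uses known chemistry and replaces catalyst/base control by protecting-group control; it sets out from 6 (and uses 5) and comes back to the route at 9. Apigenin 6 is mono-benzylated at its most acidic 7-OH (2, 1.05 equiv, K2CO3, DMF, rt) to 7-O-benzylapigenin F1, whose only unchelated phenol is the 4'-OH. Standard ligand-accelerated Ullmann diaryl ether coupling of F1 with 5 (CuI, picolinic acid, K3PO4, DMSO, 90 °C) gives di-O-benzylcryptomerin A F2. Hydrogenolysis of both benzyl ethers under the step-4 conditions gives 9.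

Step 2 (regioselective mono-iodination). The risks are 8-iodo and 6,8-diiodo by-products. The fallback replaces reagent-controlled substitution by delivery of iodine from a metal phenoxide; it sets out from 3 and comes back at 5. Treatment of 3 with thallium(I) acetate in CH2Cl2 gives the thallium(I) 5-phenoxide of 7-O-benzylacacetin F3. Addition of I2 (1 equiv, rt) then places iodine only on the single free ortho carbon of that phenoxide, C-6 (the classical thallium(I) carboxylate/iodine ortho-iodination of phenols), to give 5.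

Step 4 (hydrogenolysis). The risks are partial reduction of a chromone C2=C3 bond, catalyst poisoning by traces of copper or iodide, and poor solubility of the biflavone. The fallback changes the protecting-group strategy to an acid-labile acetal, so that the last step is a hydrolysis and not a reduction; it sets out from 1 and comes back at 9. Acacetin 1 with chloromethyl methyl ether and i-Pr2NEt (CH2Cl2, 0 °C) gives 7-O-(methoxymethyl)acacetin F4. Iodination as in step 2 (4, CaCO3) gives 6-iodo-7-O-(methoxymethyl)acacetin F5. Coupling with 6 as in step 3 gives mono-O-(methoxymethyl)cryptomerin A F6. HCl (3 M) in MeOH–THF at 50 °C removes the acetal and gives 9.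

**Further compounds**
F1 | step 3 | 7-O-benzylapigenin; 7-(benzyloxy)-5-hydroxy-2-(4-hydroxyphenyl)-4H-chromen-4-one | O=c1cc(-c2ccc(O)cc2)oc2cc(OCc3ccccc3)cc(O)c12
F2 | step 3 | di-O-benzylcryptomerin A; 7-(benzyloxy)-6-[4-(7-(benzyloxy)-5-hydroxy-4-oxo-4H-chromen-2-yl)phenoxy]-5-hydroxy-2-(4-methoxyphenyl)-4H-chromen-4-one | COc1ccc(-c2cc(=O)c3c(O)c(Oc4ccc(-c5cc(=O)c6c(O)cc(OCc8ccccc8)cc6o5)cc4)c(OCc7ccccc7)cc3o2)cc1
F3 | step 2 | thallium(I) 7-(benzyloxy)-2-(4-methoxyphenyl)-4-oxo-4H-chromen-5-olate | [Tl+].COc1ccc(-c2cc(=O)c3c([O-])cc(OCc4ccccc4)cc3o2)cc1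
F4 | step 4 | 7-O-(methoxymethyl)acacetin; 5-hydroxy-7-(methoxymethoxy)-2-(4-methoxyphenyl)-4H-chromen-4-one | COc1ccc(-c2cc(=O)c3c(O)cc(OCOC)cc3o2)cc1
F5 | step 4 | 6-iodo-7-O-(methoxymethyl)acacetin; 5-hydroxy-6-iodo-7-(methoxymethoxy)-2-(4-methoxyphenyl)-4H-chromen-4-one | COc1ccc(-c2cc(=O)c3c(O)c(I)c(OCOC)cc3o2)cc1
F6 | step 4 | mono-O-(methoxymethyl)cryptomerin A; 6-[4-(5,7-dihydroxy-4-oxo-4H-chromen-2-yl)phenoxy]-5-hydroxy-7-(methoxymethoxy)-2-(4-methoxyphenyl)-4H-chromen-4-one | COc1ccc(-c2cc(=O)c3c(O)c(Oc4ccc(-c5cc(=O)c6c(O)cc(O)cc6o5)cc4)c(OCOC)cc3o2)cc1
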